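## Analysis of the target

The target 25 (C36H26O20) is an achiral, open-chain hexamer in which six benzene rings, lettered A to F from the 2,4,6-trihydroxyphenyl end to the 3,4,5-trihydroxyphenyl end, are joined by five diaryl ether oxygens and carry fifteen free phenolic hydroxyls. There is no stereocentre and the ethers rotate freely, so the problem is purely one of constitution. Rings A, B, D, E and F are tetraoxygenated, whereas ring C alone is pentaoxygenated: aryloxy groups on the adjacent carbons C1 (oxygen shared with C4 of ring B) and C2 (oxygen shared with C1 of ring D), hydroxyls on C3, C4 and C5, and its only hydrogen on C6. The sense of the ether links turns at ring C: toward ring A each bridging oxygen sits on a doubly oxygen-flanked carbon of the outer ring, and toward ring F it sits on the doubly flanked carbon of the inner ring (C2 of ring C, C4 of rings D and E). The free polyphenol is electron-rich and oxidises readily in air and base, so the hydroxyls must travel masked (as methyl ethers here) and be released fifteen at once without harm to the diaryl ethers. The difficulty is twofold: every ether bond has a hindered, electron-rich, doubly ortho-oxygenated carbon on one side, and all six rings share the same phloroglucinol-derived oxygenation, so no ring C–H can be halogenated or metallated selectively late on. The strategy rests on the C1/C2 pair of aryloxy carbons of ring C next to the oxygenated C3–C5 block, which is the pattern that 3,4,5-trimethoxybenzyne writes when an oxygen nucleophile enters at C1 and an electrophile at C2.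

## Retrosynthetic reasoning

**Target 25 to 24.** All fifteen O–H bonds are traced back to O–CH3 bonds. Methyl ethers survive every base, organometallic, peracid and metal-mediated step of the route and are the form in which the building blocks are available. The forward reaction must cleave fifteen aryl methyl ethers by Lewis-acid dealkylation and leave the five diaryl ethers intact.

**24 to 16 and 23.** The hexamer is cut at the oxygen–C2 bond of ring C, between the ring D oxygen and ring C. This divides the molecule into two three-ring halves and places the leaving group on ring C and the nucleophilic oxygen on ring D, where the hydroxyl of 23 has only hydrogen neighbours. The forward step is a copper-catalysed Ullmann etherification in which only the iodide 16 bears the steric load.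

**16 to 11, 6 and 12 (key disconnection).** Two bonds on adjacent carbons of ring C are cut together: the ring B oxygen–C1 bond and the C2–iodine bond. Both fragments then collapse onto the aryne 14, which is released from the silylaryl triflate 6. The phenol 11 supplies the oxygen nucleophile and the perfluoroalkyl iodide 12 supplies electrophilic iodine. This disconnection is chosen over any stepwise alternative because a C–H bond at C2 could not be iodinated selectively afterwards. It also makes the hindered 2,6-dimethoxyphenoxide the nucleophile toward a carbon with no ortho substituent at the moment of attack. The forward reaction must add oxygen at C1 and not C2, and must trap the C2 carbanion 15 with iodine before any proton reaches it.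

**11 to 9, then to 7 and 8.** The hindered hydroxyl of 11 is traced to a formyl group (Baeyer–Villiger/Dakin oxidation via the formate 10). That formyl group is the para activator for cutting the ring A oxygen–ring B bond by SNAr between phenol 7 and aryl fluoride 8. The hindered oxygen is again the nucleophile and the fluorinated carbon of 8 has only hydrogen neighbours.

**6 to 3, 2 and 1.** The silyl and triflyloxy groups on adjacent carbons go back to a bromine and a silyloxy group in 3. Halogen–metal exchange, a retro-Brook shift (via 4 and 5) and triflation connect them. Compound 3 comes from bromophenol 2 by O-silylation and 2 from phenol 1 by bromination at one of its two equivalent free positions. The sequence places silicon next to the methoxy-bearing C3, which is what the regiochemistry of 14 requires.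

**23 to 22, then to 20 and 21; 20 to 18, then to 17 and 8.** The ring D hydroxyl of 23 is masked as the bromide in 22 and revealed by palladium-catalysed hydroxylation. Ring F is removed from 22 at the ring E oxygen–ring F bond, which leaves the hindered phenol 20 and the boronic acid 21, in which ring F is bought complete. An oxidative copper coupling joins the two at room temperature, where the aryl bromide of 20 is untouched. This keeps the aryne 14 for the one place where two adjacent carbons must be functionalised together. The hindered phenol 20 is the bromo analogue of 11 and is made the same way from 17 and 8 through aldehyde 18 and formate 19.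

## Alternatives that were turned down

**Alternative 1:** Ring C would be built from a four-membered ring, with the C5–C6 bond of ring C formed last. The precursor is 4-[(tert-butyldimethylsilyl)oxy]-4-{1-[2,6-dimethoxy-4-(2,4,6-trimethoxyphenoxy)phenoxy]ethenyl}-2,3-dimethoxycyclobut-2-en-1-one A2, reached from dimethyl squarate A3 by addition of an α-aryloxyvinyl nucleophile and O-silylation. On heating, A2 should undergo 4π electrocyclic ring opening, 6π electrocyclic closure and tautomerisation to 5-[2,6-dimethoxy-4-(2,4,6-trimethoxyphenoxy)phenoxy]-4-[(tert-butyldimethylsilyl)oxy]-2,3-dimethoxyphenol A1.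
- For: the place of every oxygen is fixed by connectivity and the C2 and C5 oxygens emerge differentiated. On positional certainty this is stronger than the chosen strategy, which depends on the polarisation of a triple bond.
- Against: the vinyl nucleophile must be made from the hindered phenol 11 and metallated in a molecule whose ring positions between two oxygens are themselves acidic. After the ring expansion, C5 must be methylated and C2 desilylated. The ring D ether must then be formed with a phenol flanked by aryloxy and methoxy groups as nucleophile, so the hard coupling is inverted, not removed.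
- Comparison: about five operations on the AB unit would lead to a ring C intermediate that the aryne step delivers in one, already carrying a leaving group at C2. The chosen route gives up certainty by construction for convergence and relies on the well-understood directing effect of a 3-alkoxy group on an aryne.

**Alternative 2:** Ring A would be made last from acyclic carbon. The five-ring aryloxymalonate A6 and dimethyl 3-oxopentanedioate A5 would undergo a double Claisen condensation (Mg(OMe)2 or NaOMe) forming two C–C bonds and, after enolisation, the dimethyl 2,4,6-trihydroxy-5-aryloxybenzene-1,3-dicarboxylate A4.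
- For: the oxygen on ring A never has to be joined to an aromatic carbon by coupling, and the three ring A hydroxyls arrive free.
- Against: the condensation would be the last construction step on a large substrate. The electrophilic esters of A6 sit on a carbon that bears a bulky aryloxy group and an acidic hydrogen, so enolisation of A6 competes with acylation. A4 then needs double ester hydrolysis and decarboxylation on a free phloroglucinol. The alternative also addresses the least difficult ring: the vicinal diether of ring C inside A6 remains unsolved.
- Comparison: it is equal to the chosen route only in avoiding a coupling at the hindered ring A oxygen, which the chosen route handles by a simple SNAr with that oxygen as nucleophile (step 4). It adds several steps and removes none.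

**Alternative 3:** Three aryl C–OH bonds (para hydroxyl of ring A, C4 of ring C, C4 of ring F) would be traced to formyl groups. The hexameric trialdehyde A8 would undergo a threefold peracid Baeyer–Villiger oxidation and formate hydrolysis to the triphenol A7.
- For: each formyl group first activates its ring for SNAr ether formation at the para carbon and then becomes a hydroxyl. All reaction types are thoroughly established, and on precedent this is stronger than an aryne three-component coupling.
- Against: a formyl group at C4 of ring C activates C1 but is meta to C2, so the ether at the most congested carbon still needs a different, unactivated method. On ring A the SNAr would have to occur at a fluorinated carbon flanked by two methoxy groups. The build-up is linear, the triple oxidation comes late on a hexamer of electron-rich rings, and A7 must then be re-methylated or carried as a mixed ether.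
- Comparison: the chosen route keeps this formyl logic where it fits (rings B and E, steps 4–5 and 7–8). At ring C it uses the aryne, which functionalises C1 and C2 together and keeps the synthesis convergent (three rings plus three rings).

Key step: step 6

Remark on the chemistry: on ring C the carbon bonded to the ring B oxygen is C1 and the carbon bonded to the ring D oxygen is C2; all fifteen hydroxyls are carried as methyl ethers, and 1, 7, 8, 12, 17 and 21 are taken as purchasable.

## Route

**Step 1**
Reactants: 1 3,4,5-trimethoxyphenol
Product: 2 2-bromo-3,4,5-trimethoxyphenol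
Conditions: NBS (1.0 equiv), CH2Cl2, −78 °C to 0 °C
Reagents that add atoms: N-bromosuccinimide, O=C1CCC(=O)N1Br
Why: Electrophilic aromatic bromination; the only free ring positions, C2 and C6, are equivalent and strongly activated, so one equivalent of NBS at low temperature should stop at the monobromide.

**Step 2**
Reactants: 2 2-bromo-3,4,5-trimethoxyphenol
Product: 3 (2-bromo-3,4,5-trimethoxyphenoxy)trimethylsilane
Conditions: HMDS, THF, 65 °C; evaporate
Reagents that add atoms: hexamethyldisilazane, C[Si](C)(C)N[Si](C)(C)C
Why: O-silylation of a phenol with HMDS; ammonia is the only by-product, so the silyl ether can be used after evaporation.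

**Step 3**
Reactants: 3 (2-bromo-3,4,5-trimethoxyphenoxy)trimethylsilane
Product: 6 3,4,5-trimethoxy-2-(trimethylsilyl)phenyl trifluoromethanesulfonate, via aryllithium 4 (not isolated), via lithium 2-silylphenoxide 5 (not isolated)
Conditions: n-BuLi, THF, −78 °C; then Tf2O, −78 °C to 0 °C
Reagents that add atoms: trifluoromethanesulfonic anhydride, O=S(=O)(OS(=O)(=O)C(F)(F)F)C(F)(F)F; n-butyllithium, [Li]CCCC (lithium of 4 and 5 only)
Why: Bromine–lithium exchange gives 4, whose carbanion attacks the neighbouring O–Si group (retro-Brook 1,3 O-to-C silyl shift) to give phenoxide 5, which is triflated in the same flask; this is the standard route to 2-silylaryl triflates.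

**Step 4**
Reactants: 7 2,4,6-trimethoxyphenol; 8 4-fluoro-2,6-dimethoxybenzaldehyde
Product: 9 2,6-dimethoxy-4-(2,4,6-trimethoxyphenoxy)benzaldehyde
Conditions: Cs2CO3, DMSO, 110 °C
Reagents that add atoms: none
Why: SNAr (addition–elimination) of the phenoxide on the aryl fluoride para to the formyl group; the fluorinated carbon has only hydrogen neighbours, so the hindered but electron-rich phenoxide of 7 can reach it, and the methoxy groups of 8 are meta to the site of attack.

**Step 5**
Reactants: 9 2,6-dimethoxy-4-(2,4,6-trimethoxyphenoxy)benzaldehyde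
Product: 11 2,6-dimethoxy-4-(2,4,6-trimethoxyphenoxy)phenol, via aryl formate 10 (not isolated)
Conditions: mCPBA (1.2 equiv), CH2Cl2, 0 °C to rt; bicarbonate wash; then K2CO3 (cat.), MeOH, rt
Reagents that add atoms: 3-chloroperoxybenzoic acid, OOC(=O)c1cccc(Cl)c1
Why: Baeyer–Villiger (Dakin-type) oxidation; the electron-rich 2,6-dimethoxyaryl group migrates in preference to hydrogen to give formate 10, which is methanolysed to the phenol.

**Step 6**
Reactants: 11 2,6-dimethoxy-4-(2,4,6-trimethoxyphenoxy)phenol; 6 3,4,5-trimethoxy-2-(trimethylsilyl)phenyl trifluoromethanesulfonate; 12 nonafluoro-1-iodobutane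
Product: 16 1-[2,6-dimethoxy-4-(2,4,6-trimethoxyphenoxy)phenoxy]-2-iodo-3,4,5-trimethoxybenzene, via potassium phenoxide 13 (not isolated), via 3,4,5-trimethoxybenzyne 14 (not isolated), via arylpotassium 15 (not isolated)
Conditions: KH, THF, 0 °C; then 6 (1.5 equiv), 12 (3 equiv), KF, 18-crown-6, THF, 0 °C to rt, dark
Reagents that add atoms: potassium hydride, [KH] (potassium of 13 and 15 only)
Why: KH converts 11 into the phenoxide 13 with H2 as the only by-product, so no proton donor remains; fluoride then attacks the silicon of 6 and triflate leaves, giving aryne 14 by 1,2-elimination. The σ-withdrawing C3 methoxy group distorts the triple bond and stabilises negative charge at C2, and it also shields C2, so the hindered phenoxide oxygen adds at C1, forming the ring B oxygen–C1 bond and leaving arylpotassium 15 with its carbanion between the new aryloxy group and the methoxy group. Compound 15 then abstracts iodine from 12 by halogen–metal exchange, which is pulled forward because the perfluorobutyl anion is the better-stabilised carbanion and is lost irreversibly as octafluorobut-1-ene and fluoride. The closest known reaction type is the three-component 1,2-difunctionalisation of arynes from 2-silylaryl triflates with a heteroatom nucleophile and a halogen donor, together with the O-arylation of phenols by arynes; the aryloxide–iodine pairing extends that class. No ring is closed and no stereocentre is formed. Two selectivities are needed: addition at C1 over C2, secured by the C3 methoxy group, and iodination over protonation, secured by the preformed phenoxide, the aprotic ether solvent and the excess of 12; exclusion of light suppresses electron transfer from the phenoxide to 12.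

**Step 7**
Reactants: 17 4-bromo-2,6-dimethoxyphenol; 8 4-fluoro-2,6-dimethoxybenzaldehyde
Product: 18 4-(4-bromo-2,6-dimethoxyphenoxy)-2,6-dimethoxybenzaldehyde
Conditions: Cs2CO3, DMSO, 110 °C
Reagents that add atoms: none
Why: SNAr as in step 4; the aryl bromide of 17 sits on an unactivated ring and is inert to addition–elimination, so it survives as the masked ring D hydroxyl.

**Step 8**
Reactants: 18 4-(4-bromo-2,6-dimethoxyphenoxy)-2,6-dimethoxybenzaldehyde
Product: 20 4-(4-bromo-2,6-dimethoxyphenoxy)-2,6-dimethoxyphenol, via aryl formate 19 (not isolated)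
Conditions: mCPBA (1.2 equiv), CH2Cl2, 0 °C to rt; bicarbonate wash; then K2CO3 (cat.), MeOH, rt
Reagents that add atoms: 3-chloroperoxybenzoic acid, OOC(=O)c1cccc(Cl)c1
Why: Baeyer–Villiger (Dakin-type) oxidation as in step 5; the aryl bromide is inert to peracid.

**Step 9**
Reactants: 20 4-(4-bromo-2,6-dimethoxyphenoxy)-2,6-dimethoxyphenol; 21 (3,4,5-trimethoxyphenyl)boronic acid
Product: 22 5-bromo-2-[3,5-dimethoxy-4-(3,4,5-trimethoxyphenoxy)phenoxy]-1,3-dimethoxybenzene
Conditions: 21 (2.0 equiv), Cu(OAc)2 (1.0 equiv), pyridine (5 equiv), 4 Å MS, CH2Cl2, rt, dry air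
Reagents that add atoms: none
Why: Chan–Lam–Evans oxidative coupling of a phenol with an arylboronic acid: the aryl group passes from boron to divalent copper, oxidation to trivalent copper and C–O reductive elimination give the diaryl ether, and dioxygen returns the copper to the divalent state. The electron-rich boronic acid transmetallates readily, doubly ortho-substituted phenols are accepted in this coupling, and the aryl bromide does not react with copper at room temperature.

**Step 10**
Reactants: 22 5-bromo-2-[3,5-dimethoxy-4-(3,4,5-trimethoxyphenoxy)phenoxy]-1,3-dimethoxybenzene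
Product: 23 4-[3,5-dimethoxy-4-(3,4,5-trimethoxyphenoxy)phenoxy]-3,5-dimethoxyphenol
Conditions: Pd2(dba)3 (cat.), tBuXPhos, KOH, 1,4-dioxane/H2O, 100 °C
Reagents that add atoms: potassium hydroxide, [K+].[OH-]
Why: Palladium-catalysed hydroxylation of an aryl bromide: oxidative addition to zerovalent palladium, bromide–hydroxide exchange and C–O reductive elimination promoted by the bulky biaryl phosphine; methyl and diaryl ethers are inert to aqueous KOH.

**Step 11**
Reactants: 16 1-[2,6-dimethoxy-4-(2,4,6-trimethoxyphenoxy)phenoxy]-2-iodo-3,4,5-trimethoxybenzene; 23 4-[3,5-dimethoxy-4-(3,4,5-trimethoxyphenoxy)phenoxy]-3,5-dimethoxyphenol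
Product: 24 1-[2,6-dimethoxy-4-(2,4,6-trimethoxyphenoxy)phenoxy]-2-{4-[3,5-dimethoxy-4-(3,4,5-trimethoxyphenoxy)phenoxy]-3,5-dimethoxyphenoxy}-3,4,5-trimethoxybenzene
Conditions: CuI (20 mol%), picolinic acid (40 mol%), K3PO4, DMSO, 100 °C, argon
Reagents that add atoms: none
Why: Ullmann-type copper-catalysed diaryl ether synthesis; the picolinate-ligated copper phenoxide system is suited to ortho-substituted aryl iodides, and the phenol 23 has no ortho substituent, so only the iodide carries steric load.

**Step 12**
Reactants: 24 1-[2,6-dimethoxy-4-(2,4,6-trimethoxyphenoxy)phenoxy]-2-{4-[3,5-dimethoxy-4-(3,4,5-trimethoxyphenoxy)phenoxy]-3,5-dimethoxyphenoxy}-3,4,5-trimethoxybenzene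
Product: 25 5-[2,6-dihydroxy-4-(2,4,6-trihydroxyphenoxy)phenoxy]-4-{4-[3,5-dihydroxy-4-(3,4,5-trihydroxyphenoxy)phenoxy]-3,5-dihydroxyphenoxy}benzene-1,2,3-triol (CNP0270681.0)
Conditions: BBr3 (about 3 equiv per OMe), CH2Cl2, −78 °C to rt; then H2O, 0 °C, under argon
Reagents that add atoms: none
Why: Lewis-acid cleavage of aryl methyl ethers: BBr3 coordinates each methoxy oxygen and bromide attacks the methyl carbon (SN2), while the diaryl ether oxygens carry no sp3 carbon and cannot be dealkylated; hydrolysis releases the fifteen phenols.

## Compound list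

1 | 3,4,5-trimethoxyphenol | COc1cc(O)cc(OC)c1OC | starting material
2 | 2-bromo-3,4,5-trimethoxyphenol | COc1cc(O)c(Br)c(OC)c1OC | intermediate
3 | (2-bromo-3,4,5-trimethoxyphenoxy)trimethylsilane | COc1cc(O[Si](C)(C)C)c(Br)c(OC)c1OC | intermediate
4 | (2-lithio-3,4,5-trimethoxyphenoxy)trimethylsilane | COc1cc(O[Si](C)(C)C)c([Li])c(OC)c1OC | intermediate
5 | lithium 3,4,5-trimethoxy-2-(trimethylsilyl)phenoxide | COc1cc([O-])c([Si](C)(C)C)c(OC)c1OC.[Li+] | intermediate
6 | 3,4,5-trimethoxy-2-(trimethylsilyl)phenyl trifluoromethanesulfonate | COc1cc(OS(=O)(=O)C(F)(F)F)c([Si](C)(C)C)c(OC)c1OC | intermediate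
7 | 2,4,6-trimethoxyphenol | COc1cc(OC)c(O)c(OC)c1 | starting material
8 | 4-fluoro-2,6-dimethoxybenzaldehyde | COc1cc(F)cc(OC)c1C=O | starting material
9 | 2,6-dimethoxy-4-(2,4,6-trimethoxyphenoxy)benzaldehyde | COc1cc(OC)c(Oc2cc(OC)c(C=O)c(OC)c2)c(OC)c1 | intermediate
10 | 2,6-dimethoxy-4-(2,4,6-trimethoxyphenoxy)phenyl formate | COc1cc(OC)c(Oc2cc(OC)c(OC=O)c(OC)c2)c(OC)c1 | intermediate
11 | 2,6-dimethoxy-4-(2,4,6-trimethoxyphenoxy)phenol | COc1cc(OC)c(Oc2cc(OC)c(O)c(OC)c2)c(OC)c1 | intermediate
12 | nonafluoro-1-iodobutane | FC(F)(F)C(F)(F)C(F)(F)C(F)(F)I | starting material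
13 | potassium 2,6-dimethoxy-4-(2,4,6-trimethoxyphenoxy)phenoxide | COc1cc(OC)c(Oc2cc(OC)c([O-])c(OC)c2)c(OC)c1.[K+] | intermediate
14 | 3,4,5-trimethoxybenzyne (1,2-didehydro-3,4,5-trimethoxybenzene) | COC1=CC#CC(OC)=C1OC | intermediate
15 | {2-[2,6-dimethoxy-4-(2,4,6-trimethoxyphenoxy)phenoxy]-4,5,6-trimethoxyphenyl}potassium | COc1cc(OC)c(Oc2cc(OC)c(Oc3cc(OC)c(OC)c(OC)c3[K])c(OC)c2)c(OC)c1 | intermediate
16 | 1-[2,6-dimethoxy-4-(2,4,6-trimethoxyphenoxy)phenoxy]-2-iodo-3,4,5-trimethoxybenzene | COc1cc(OC)c(Oc2cc(OC)c(Oc3cc(OC)c(OC)c(OC)c3I)c(OC)c2)c(OC)c1 | intermediate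
17 | 4-bromo-2,6-dimethoxyphenol | COc1cc(Br)cc(OC)c1O | starting material
18 | 4-(4-bromo-2,6-dimethoxyphenoxy)-2,6-dimethoxybenzaldehyde | COc1cc(Br)cc(OC)c1Oc1cc(OC)c(C=O)c(OC)c1 | intermediate
19 | 4-(4-bromo-2,6-dimethoxyphenoxy)-2,6-dimethoxyphenyl formate | COc1cc(Br)cc(OC)c1Oc1cc(OC)c(OC=O)c(OC)c1 | intermediate
20 | 4-(4-bromo-2,6-dimethoxyphenoxy)-2,6-dimethoxyphenol | COc1cc(Br)cc(OC)c1Oc1cc(OC)c(O)c(OC)c1 | intermediate
21 | (3,4,5-trimethoxyphenyl)boronic acid | COc1cc(B(O)O)cc(OC)c1OC | starting material
22 | 5-bromo-2-[3,5-dimethoxy-4-(3,4,5-trimethoxyphenoxy)phenoxy]-1,3-dimethoxybenzene | COc1cc(Br)cc(OC)c1Oc1cc(OC)c(Oc2cc(OC)c(OC)c(OC)c2)c(OC)c1 | intermediate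
23 | 4-[3,5-dimethoxy-4-(3,4,5-trimethoxyphenoxy)phenoxy]-3,5-dimethoxyphenol | COc1cc(O)cc(OC)c1Oc1cc(OC)c(Oc2cc(OC)c(OC)c(OC)c2)c(OC)c1 | intermediate
24 | 1-[2,6-dimethoxy-4-(2,4,6-trimethoxyphenoxy)phenoxy]-2-{4-[3,5-dimethoxy-4-(3,4,5-trimethoxyphenoxy)phenoxy]-3,5-dimethoxyphenoxy}-3,4,5-trimethoxybenzene | COc1cc(OC)c(Oc2cc(OC)c(Oc3cc(OC)c(OC)c(OC)c3Oc3cc(OC)c(Oc4cc(OC)c(Oc5cc(OC)c(OC)c(OC)c5)c(OC)c4)c(OC)c3)c(OC)c2)c(OC)c1 | intermediate
25 | 5-[2,6-dihydroxy-4-(2,4,6-trihydroxyphenoxy)phenoxy]-4-{4-[3,5-dihydroxy-4-(3,4,5-trihydroxyphenoxy)phenoxy]-3,5-dihydroxyphenoxy}benzene-1,2,3-triol | Oc1cc(O)c(Oc2cc(O)c(Oc3cc(O)c(O)c(O)c3Oc3cc(O)c(Oc4cc(O)c(Oc5cc(O)c(O)c(O)c5)c(O)c4)c(O)c3)c(O)c2)c(O)c1 | target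

## Step count and least certain steps

Total: 12 steps. Longest linear sequence: 6 steps (steps 7, 8, 9, 10, 11, 12). The route is convergent: 16 is made in six steps with a longest chain of four (steps 1, 2, 3 and 6), and 23 in four steps (steps 7 to 10).

**Step 6 (key step).** The most likely failure is protonation of the C2 carbanion before iodine transfer, by traces of water or by any phenol not converted to phenoxide. That would leave a C–H bond which cannot be iodinated selectively afterwards, because rings A, B and C are equally activated. Electron transfer from the phenoxide to the perfluoroalkyl iodide, leading to perfluoroalkylation, is a second possible diversion. The step is an extension of known three-component aryne couplings, not a demonstrated case.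
Fallback: the vicinal oxygen–iodine pair is set by SNAr and Dakin chemistry instead of the aryne. The fallback sets out from 8 and 11 and returns at 16. Aldehyde 8 would be iodinated (NIS, cat. TFA, MeCN) at the position ortho to fluorine and ortho/para to the methoxy groups, giving 4-fluoro-3-iodo-2,6-dimethoxybenzaldehyde F1. SNAr of the phenoxide of 11 on F1 (Cs2CO3, DMSO, 110–120 °C) should give 4-[2,6-dimethoxy-4-(2,4,6-trimethoxyphenoxy)phenoxy]-3-iodo-2,6-dimethoxybenzaldehyde F2. Baeyer–Villiger oxidation (mCPBA, CH2Cl2) to 4-[2,6-dimethoxy-4-(2,4,6-trimethoxyphenoxy)phenoxy]-3-iodo-2,6-dimethoxyphenyl formate F3 and methanolysis would give 4-[2,6-dimethoxy-4-(2,4,6-trimethoxyphenoxy)phenoxy]-3-iodo-2,6-dimethoxyphenol F4. O-Methylation (MeI, K2CO3, acetone) converts F4 into 16.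

**Step 11.** The C2 iodide is flanked by a bulky aryloxy group and a methoxy group. The copper phenoxide may fail to engage it, so that reductive loss of iodine or stalling outruns C–O bond formation.
Fallback: the roles of the partners are exchanged, so that only a small hydroxide has to enter the congested position. The fallback sets out from 16 and 22 and returns at 24. Iodide 16 would be hydroxylated under the conditions of step 10 (Pd2(dba)3, tBuXPhos, KOH, dioxane/H2O) to 6-[2,6-dimethoxy-4-(2,4,6-trimethoxyphenoxy)phenoxy]-2,3,4-trimethoxyphenol F5. F5 would then be coupled as the hindered phenol with the unhindered aryl bromide 22 (CuI, picolinic acid, K3PO4, DMSO, 110 °C) to give 24.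

**Step 12.** Cleavage at fifteen sites may stop short and leave partly methylated congeners, and the free polyphenol may oxidise during isolation.
Fallback: a derivatise–purify–release sequence from 24 to 25. After the BBr3 treatment the crude product would be peracetylated in the same work-up (Ac2O, pyridine) to the pentadecaacetate of the target F6. F6 is stable to air and silica and separable from incompletely demethylated material, which can be resubmitted. Mild deacetylation (HCl in MeOH, argon) would then give 25.

**Step 9.** The doubly ortho-substituted phenol 20 may bind and couple at copper only slowly, so that the boronic acid 21 is consumed by protodeboronation, oxidative homocoupling or hydroxylation before the ether forms.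
Fallback: the ring F ether is made by aryne O-arylation instead of a copper coupling, with neither boron nor a metal involved. The fallback sets out from 20 and 6 and returns at 22. Treating phenol 20 and triflate 6 (1.3 equiv) with CsF in MeCN at rt would release the aryne 14 again. The phenoxide should add at the aryne carbon remote from the C3 methoxy group, and the adjacent carbanion is protonated by the phenol or by acetonitrile. This would give 22 directly, with ring F as the 3,4,5-trimethoxyphenyl group. The aryl bromide is inert to fluoride, and no new compound is made (F0).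

## Further compounds

F1 | step 6 | 4-fluoro-3-iodo-2,6-dimethoxybenzaldehyde | COc1cc(F)c(I)c(OC)c1C=O
F2 | step 6 | 4-[2,6-dimethoxy-4-(2,4,6-trimethoxyphenoxy)phenoxy]-3-iodo-2,6-dimethoxybenzaldehyde | COc1cc(OC)c(Oc2cc(OC)c(Oc3cc(OC)c(C=O)c(OC)c3I)c(OC)c2)c(OC)c1
F3 | step 6 | 4-[2,6-dimethoxy-4-(2,4,6-trimethoxyphenoxy)phenoxy]-3-iodo-2,6-dimethoxyphenyl formate | COc1cc(OC)c(Oc2cc(OC)c(Oc3cc(OC)c(OC=O)c(OC)c3I)c(OC)c2)c(OC)c1
F4 | step 6 | 4-[2,6-dimethoxy-4-(2,4,6-trimethoxyphenoxy)phenoxy]-3-iodo-2,6-dimethoxyphenol | COc1cc(OC)c(Oc2cc(OC)c(Oc3cc(OC)c(O)c(OC)c3I)c(OC)c2)c(OC)c1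
F5 | step 11 | 6-[2,6-dimethoxy-4-(2,4,6-trimethoxyphenoxy)phenoxy]-2,3,4-trimethoxyphenol | COc1cc(OC)c(Oc2cc(OC)c(Oc3cc(OC)c(OC)c(OC)c3O)c(OC)c2)c(OC)c1
F6 | step 12 | pentadecaacetate of the target | CC(=O)Oc1cc(OC(C)=O)c(Oc2cc(OC(C)=O)c(Oc3cc(OC(C)=O)c(OC(C)=O)c(OC(C)=O)c3Oc3cc(OC(C)=O)c(Oc4cc(OC(C)=O)c(Oc5cc(OC(C)=O)c(OC(C)=O)c(OC(C)=O)c5)c(OC(C)=O)c4)c(OC(C)=O)c3)c(OC(C)=O)c2)c(OC(C)=O)c1
F0 | step 9 | none | none
A1 | alternative 1 | 5-[2,6-dimethoxy-4-(2,4,6-trimethoxyphenoxy)phenoxy]-4-[(tert-butyldimethylsilyl)oxy]-2,3-dimethoxyphenol | COc1cc(OC)c(Oc2cc(OC)c(Oc3cc(O)c(OC)c(OC)c3O[Si](C)(C)C(C)(C)C)c(OC)c2)c(OC)c1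
A2 | alternative 1 | 4-[(tert-butyldimethylsilyl)oxy]-4-{1-[2,6-dimethoxy-4-(2,4,6-trimethoxyphenoxy)phenoxy]ethenyl}-2,3-dimethoxycyclobut-2-en-1-one | COC1=C(OC)C(O[Si](C)(C)C(C)(C)C)(C(=C)Oc2c(OC)cc(Oc3c(OC)cc(OC)cc3OC)cc2OC)C1=O
A3 | alternative 1 | dimethyl squarate (3,4-dimethoxycyclobut-3-ene-1,2-dione) | COC1=C(OC)C(=O)C1=O
A4 | alternative 2 | dimethyl 2,4,6-trihydroxy-5-(methylated five-ring aryloxy)benzene-1,3-dicarboxylate | COC(=O)c1c(O)c(C(=O)OC)c(O)c(Oc2cc(OC)c(Oc3cc(OC)c(OC)c(OC)c3Oc3cc(OC)c(Oc4cc(OC)c(Oc5cc(OC)c(OC)c(OC)c5)c(OC)c4)c(OC)c3)c(OC)c2)c1O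
A5 | alternative 2 | dimethyl 3-oxopentanedioate | COC(=O)CC(=O)CC(=O)OC
A6 | alternative 2 | dimethyl 2-(methylated five-ring aryloxy)propanedioate | COC(=O)C(Oc1cc(OC)c(Oc2cc(OC)c(OC)c(OC)c2Oc2cc(OC)c(Oc3cc(OC)c(Oc4cc(OC)c(OC)c(OC)c4)c(OC)c3)c(OC)c2)c(OC)c1)C(=O)OC
A7 | alternative 3 | methylated hexamer with free hydroxyls para to the ether on ring A, at C4 of ring C and at C4 of ring F | Oc1cc(OC)c(Oc2cc(OC)c(Oc3cc(OC)c(O)c(OC)c3Oc3cc(OC)c(Oc4cc(OC)c(Oc5cc(OC)c(O)c(OC)c5)c(OC)c4)c(OC)c3)c(OC)c2)c(OC)c1
A8 | alternative 3 | methylated hexameric trialdehyde | O=Cc1cc(OC)c(Oc2cc(OC)c(Oc3cc(OC)c(C=O)c(OC)c3Oc3cc(OC)c(Oc4cc(OC)c(Oc5cc(OC)c(C=O)c(OC)c5)c(OC)c4)c(OC)c3)c(OC)c2)c(OC)c1
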